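**Retrosynthetic overview**
1. Target 18 ← global MOM removal from hepta-MOM ether 17.
2. 17 ← Pd-catalysed, stereoinvertive allyl–aryl coupling (cyclohexene C–aryl bond) of allylic acetate 10 with flavanone arylboronate 16.
3. 10 ← endo-selective asymmetric Diels–Alder of 2'-hydroxychalcone 6 with 1-acetoxy-3-methylbutadiene 8 (cyclohexene ring formed first; sets the aroyl/aryl carbons, trans).
4. 16 ← Rh-catalysed asymmetric 1,4-arylation of chromone 14 with bromo-arylboronic acid 13 (sets flavanone C2), then Miyaura borylation; the pyranone ring of 14 is built from acetophenone 5.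
5. All four arene rings come from resorcinol; the diene comes from 3-methylbut-2-enal.

Assumption: the sense of induction of the Rh–bisphosphine (step 13) is taken from the closest precedents; if it proves opposite, the antipodal ligand is used. For the chiral borate (step 7), whichever ligand enantiomer delivers the drawn adduct is taken.

**Electrophile half**

Step 1
Reactants: 1 resorcinol
Product: 2 2,4-dihydroxybenzaldehyde
Conditions: POCl3, DMF, MeCN, –15 °C → rt; then H2O, 50 °C
Reagents that add atoms: DMF, CN(C)C=O (formyl carbon); water, O (aldehyde oxygen)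
Why: Vilsmeier–Haack formylation goes to C4, the unhindered position ortho/para to both hydroxyls, and iminium hydrolysis gives the aldehyde.

Step 2
Reactants: 2 2,4-dihydroxybenzaldehyde
Product: 3 2,4-bis(methoxymethoxy)benzaldehyde
Conditions: MOMCl, NaH, DMF, 0 °C → rt
Reagents that add atoms: MOMCl, COCCl
Why: Williamson O-alkylation of both phenoxides; NaH also deprotonates the chelated 2-OH.

Step 3
Reactants: 1 resorcinol
Product: 4 1-(2,4-dihydroxyphenyl)ethan-1-one
Conditions: AcOH, ZnCl2, 140 °C
Reagents that add atoms: acetic acid, CC(O)=O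
Why: Nencki (ZnCl2-mediated Friedel–Crafts) C-acylation at C4 of resorcinol.

Step 4
Reactants: 4 1-(2,4-dihydroxyphenyl)ethan-1-one
Product: 5 1-[2-hydroxy-4-(methoxymethoxy)phenyl]ethan-1-one
Conditions: MOMCl (1.1 equiv), K2CO3, acetone, rt
Reagents that add atoms: MOMCl, COCCl
Why: The 2-OH is hydrogen-bonded to the ketone, so mild carbonate alkylation protects only the 4-OH.

Step 5
Reactants: 3 2,4-bis(methoxymethoxy)benzaldehyde; 5 1-[2-hydroxy-4-(methoxymethoxy)phenyl]ethan-1-one
Product: 6 (E)-3-[2,4-bis(methoxymethoxy)phenyl]-1-[2-hydroxy-4-(methoxymethoxy)phenyl]prop-2-en-1-one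
Conditions: KOH, EtOH/H2O, rt
Reagents that add atoms: none
Why: Claisen–Schmidt aldol condensation with E1cB dehydration gives the (E)-chalcone; MOM ethers are base-stable.

Step 6
Reactants: 7 3-methylbut-2-enal
Product: 8 (E)-3-methylbuta-1,3-dien-1-yl acetate
Conditions: isopropenyl acetate, p-TsOH (cat.), reflux with removal of acetone; distil
Reagents that add atoms: isopropenyl acetate, CC(=C)OC(C)=O
Why: Acid-catalysed enol-acetate exchange with γ-deprotonation gives the conjugated dienyl acetate, E isomer major (the Z isomer does not take part in step 7).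

Step 7
Reactants: 6 the 2'-hydroxychalcone; 8 (E)-3-methylbuta-1,3-dien-1-yl acetate (3 equiv)
Product: 9 (1S,5S,6R)-5-[2,4-bis(methoxymethoxy)phenyl]-6-[2-hydroxy-4-(methoxymethoxy)benzoyl]-3-methylcyclohex-2-en-1-yl acetate (OAc cis to the aroyl group, aryl trans to it)
Conditions: chiral borate from VANOL, BH3·THF and AcOH (0.5 equiv; VANOL enantiomer matched to the required configuration of 9), 4 Å MS, PhCF3, 0 °C → rt; chromatographic removal of the minor exo adduct
Reagents that add atoms: none
Why: Chiral-borate-promoted Diels–Alder of a 2'-hydroxychalcone, in which boron chelation by phenoxide and carbonyl activates the enone and blocks one face (setting C5 and C6, trans from the E-alkene), the 1-OAc/3-Me diene gives the "ortho/para" regiochemistry, and the endo transition state places OAc cis to the aroyl group (C1); this catalyst class is established for alkyl and aryl dienes and the acyloxy diene is a close but untested extension.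

Step 8
Reactants: 9 the endo cycloadduct
Product: 10 (1S,5S,6R)-6-[2,4-bis(methoxymethoxy)benzoyl]-5-[2,4-bis(methoxymethoxy)phenyl]-3-methylcyclohex-2-en-1-yl acetate
Conditions: MOMCl, i-Pr2NEt, CH2Cl2, 0 °C → rt
Reagents that add atoms: MOMCl, COCCl
Why: O-alkylation of the chelated phenol with a hindered amine base too weak to eliminate the β-acetoxy ketone; this removes the phenoxide that could O-allylate in step 15.

**Nucleophile half**

Step 9
Reactants: 1 resorcinol
Product: 11 1,3-bis(methoxymethoxy)benzene
Conditions: MOMCl, NaH, DMF, 0 °C → rt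
Reagents that add atoms: MOMCl, COCCl
Why: Double Williamson etherification.

Step 10
Reactants: 11 1,3-bis(methoxymethoxy)benzene
Product: 12 1,5-dibromo-2,4-bis(methoxymethoxy)benzene
Conditions: NBS (2.1 equiv), MeCN, 0 °C → rt
Reagents that add atoms: N-bromosuccinimide, O=C1CCC(=O)N1Br
Why: Electrophilic bromination at the two positions ortho/para to both ethers (4 and 6); the position between the ethers is hindered.

Step 11
Reactants: 12 1,5-dibromo-2,4-bis(methoxymethoxy)benzene
Product: 13 [5-bromo-2,4-bis(methoxymethoxy)phenyl]boronic acid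
Conditions: n-BuLi (1.0 equiv), THF, –78 °C; B(Oi-Pr)3; aq. NH4Cl
Reagents that add atoms: triisopropyl borate, CC(C)OB(OC(C)C)OC(C)C; water, O
Why: Mono Br/Li exchange on the symmetric dibromide (aryllithium stabilised by the ortho OMOM) followed by borate trapping and mild hydrolysis.

Step 12
Reactants: 5 1-[2-hydroxy-4-(methoxymethoxy)phenyl]ethan-1-one
Product: 14 7-(methoxymethoxy)-4H-chromen-4-one
Conditions: Me2NCH(OMe)2, toluene, 100 °C; then AcOH, 60 °C
Reagents that add atoms: DMF dimethyl acetal, COC(OC)N(C)C (chromone C2)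
Why: Enaminone formation at the methyl ketone, then mild-acid cyclisation of the ortho-phenol with loss of Me2NH (standard chromone synthesis).

Step 13
Reactants: 13 the bromo-arylboronic acid (2.5 equiv); 14 7-(methoxymethoxy)-4H-chromen-4-one
Product: 15 (2R)-2-[5-bromo-2,4-bis(methoxymethoxy)phenyl]-7-(methoxymethoxy)-2,3-dihydro-4H-chromen-4-one
Conditions: [Rh(OH)(cod)]2 (2.5 mol %), electron-poor bisphosphine (R)-MeO-F12-BIPHEP (5.5 mol %), toluene/H2O, 20 °C
Reagents that add atoms: none
Why: Rh(I)-catalysed asymmetric 1,4-addition of an arylboronic acid to a chromone (Hayashi–Miyaura type), where aryl–Rh insertion on the ligand-selected enone face sets C2 as R; low temperature suppresses retro-oxa-Michael opening and ArBr is inert to Rh(I).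

Step 14
Reactants: 15 the (2R)-bromoflavanone
Product: 16 (2R)-2-[2,4-bis(methoxymethoxy)-5-(4,4,5,5-tetramethyl-1,3,2-dioxaborolan-2-yl)phenyl]-7-(methoxymethoxy)-2,3-dihydro-4H-chromen-4-one
Conditions: Pd(OAc)2 (2 mol %), XPhos (4 mol %), B2pin2, potassium 2-ethylhexanoate, i-PrOAc, 35 °C
Reagents that add atoms: bis(pinacolato)diboron, CC1(C)OB(OC1(C)C)B1OC(C)(C)C(C)(C)O1
Why: Miyaura borylation with a lipophilic carboxylate base runs near room temperature, so the base-labile flavanone C2 stereocentre is not opened or racemised.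

**Union and endgame**

Step 15
Reactants: 10 the allylic acetate; 16 the flavanone arylboronate (1.2 equiv)
Product: 17 (2R)-2-{5-[(1R,5S,6R)-6-[2,4-bis(methoxymethoxy)benzoyl]-5-[2,4-bis(methoxymethoxy)phenyl]-3-methylcyclohex-2-en-1-yl]-2,4-bis(methoxymethoxy)phenyl}-7-(methoxymethoxy)-2,3-dihydro-4H-chromen-4-one (all-trans cyclohexene)
Conditions: Pd2(dba)3 (3 mol %), PPh3 (12 mol %), KF (3 equiv), THF/H2O (20:1), 25 → 40 °C
Reagents that add atoms: none
Why: Proposed new method: a stereoinvertive Pd(0) allyl–aryl Suzuki–Miyaura coupling on a cyclic β-acetoxy ketone (a Diels–Alder-derived 6-aroylcyclohex-2-enyl acetate), a substrate class on which it has not been shown. Pd(0) ionises the pseudoaxial acetate anti (entering on the face opposite the aroyl group), the fluoride-activated boronate transmetalates, and inner-sphere reductive elimination at the less substituted allyl terminus (CH, not C–Me) delivers the aryl on the Pd face, so the new stereocentre is set trans to the aroyl group and cis to the C5 aryl (net inversion, endo adduct → formal exo adduct). The closest known reaction is the Pd/Ni-catalysed coupling of cyclohex-2-enyl acetates or carbonates with arylboron, -tin or -zinc reagents, which proceeds with inversion.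

Step 16
Reactants: 17 the hepta-MOM ether
Product: 18 (2R)-2-{5-[(1R,5S,6R)-6-(2,4-dihydroxybenzoyl)-5-(2,4-dihydroxyphenyl)-3-methylcyclohex-2-en-1-yl]-2,4-dihydroxyphenyl}-7-hydroxy-2,3-dihydro-4H-chromen-4-one (target)
Conditions: 3 M aq. HCl, MeOH/THF, 35 °C, degassed
Reagents that add atoms: none
Why: Acid hydrolysis of the seven aryl MOM acetals under dilute acid, chosen over base because the flavanone C2 centre racemises by ring opening in base, while the trisubstituted alkene and the all-trans (thermodynamic) cyclohexene centres are stable at this acidity.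

**Compound list**
1 | resorcinol | Oc1cccc(O)c1 | starting material
2 | 2,4-dihydroxybenzaldehyde | O=Cc1ccc(O)cc1O | intermediate
3 | 2,4-bis(methoxymethoxy)benzaldehyde | COCOc1ccc(C=O)c(OCOC)c1 | intermediate
4 | 1-(2,4-dihydroxyphenyl)ethan-1-one | CC(=O)c1ccc(O)cc1O | intermediate
5 | 1-[2-hydroxy-4-(methoxymethoxy)phenyl]ethan-1-one | CC(=O)c1ccc(OCOC)cc1O | intermediate
6 | (E)-3-[2,4-bis(methoxymethoxy)phenyl]-1-[2-hydroxy-4-(methoxymethoxy)phenyl]prop-2-en-1-one | COCOc1ccc(/C=C/C(=O)c2ccc(OCOC)cc2O)c(OCOC)c1 | intermediate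
7 | 3-methylbut-2-enal | CC(C)=CC=O | starting material
8 | (E)-3-methylbuta-1,3-dien-1-yl acetate | CC(=C)/C=C/OC(C)=O | intermediate
9 | (1S,5S,6R)-5-[2,4-bis(methoxymethoxy)phenyl]-6-[2-hydroxy-4-(methoxymethoxy)benzoyl]-3-methylcyclohex-2-en-1-yl acetate | CC1=C[C@H](OC(C)=O)[C@H](C(=O)c2ccc(OCOC)cc2O)[C@@H](c2ccc(OCOC)cc2OCOC)C1 | intermediate
10 | (1S,5S,6R)-6-[2,4-bis(methoxymethoxy)benzoyl]-5-[2,4-bis(methoxymethoxy)phenyl]-3-methylcyclohex-2-en-1-yl acetate | CC1=C[C@H](OC(C)=O)[C@H](C(=O)c2ccc(OCOC)cc2OCOC)[C@@H](c2ccc(OCOC)cc2OCOC)C1 | intermediate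
11 | 1,3-bis(methoxymethoxy)benzene | COCOc1cccc(OCOC)c1 | intermediate
12 | 1,5-dibromo-2,4-bis(methoxymethoxy)benzene | COCOc1cc(OCOC)c(Br)cc1Br | intermediate
13 | [5-bromo-2,4-bis(methoxymethoxy)phenyl]boronic acid | COCOc1cc(OCOC)c(Br)cc1B(O)O | intermediate
14 | 7-(methoxymethoxy)-4H-chromen-4-one | COCOc1ccc2c(c1)occc2=O | intermediate
15 | (2R)-2-[5-bromo-2,4-bis(methoxymethoxy)phenyl]-7-(methoxymethoxy)-2,3-dihydro-4H-chromen-4-one | COCOc1cc(OCOC)c(Br)cc1[C@H]1CC(=O)c2ccc(OCOC)cc2O1 | intermediate
16 | (2R)-2-[2,4-bis(methoxymethoxy)-5-(4,4,5,5-tetramethyl-1,3,2-dioxaborolan-2-yl)phenyl]-7-(methoxymethoxy)-2,3-dihydro-4H-chromen-4-one | COCOc1cc(OCOC)c(B2OC(C)(C)C(C)(C)O2)cc1[C@H]1CC(=O)c2ccc(OCOC)cc2O1 | intermediate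
17 | hepta-MOM ether of the target (name in step 15) | CC1=C[C@@H](c2cc([C@H]3CC(=O)c4ccc(OCOC)cc4O3)c(OCOC)cc2OCOC)[C@H](C(=O)c2ccc(OCOC)cc2OCOC)[C@@H](c2ccc(OCOC)cc2OCOC)C1 | intermediate
18 | (2R)-2-{5-[(1R,5S,6R)-6-(2,4-dihydroxybenzoyl)-5-(2,4-dihydroxyphenyl)-3-methylcyclohex-2-en-1-yl]-2,4-dihydroxyphenyl}-7-hydroxy-2,3-dihydro-4H-chromen-4-one | CC1=C[C@@H](c2cc([C@H]3CC(=O)c4ccc(O)cc4O3)c(O)cc2O)[C@H](C(=O)c2ccc(O)cc2O)[C@@H](c2ccc(O)cc2O)C1 | target

**Totals**
Total steps: 16. Longest linear sequence: 7 (for example steps 1, 2, 5, 7, 8, 15, 16).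

**Three steps most likely to fail**
- **Step 15 (proposed new coupling).** The risks are elimination of the π-allyl/β-acetoxy ketone to the dienone, arylation at the methyl-bearing terminus, and partial flavanone racemisation by fluoride. Fallback with known chemistry: Suzuki–Miyaura coupling of bromide 15 with (E)-3-methylbuta-1,3-dienyl pinacolboronate to give the aryl diene, then the established chiral-borate-promoted Diels–Alder of that diene with chalcone 6, separation of the exo (all-trans) adduct from the endo one, and the same deprotection.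
- **Step 7 (asymmetric Diels–Alder with the acetoxy diene).** The risks are modest endo/exo selectivity, lower ee than with known dienes, and loss of AcOH from the boron-bound adduct. Fallback: run the cycloaddition racemically (thermal or silver-nanoparticle-catalysed, as known for 2'-hydroxychalcones) and resolve endo-9 by preparative chiral SFC.
- **Step 13 (Rh 1,4-addition with an ortho-alkoxy, electron-rich boronic acid).** The risks are protodeboronation and slow addition. Fallback: convert 12 to 5-bromo-2,4-bis(methoxymethoxy)benzaldehyde (n-BuLi, DMF), run a Claisen–Schmidt condensation with 5, cyclise with NaOAc to racemic 15, then obtain (R)-15 by Ru-catalysed transfer-hydrogenation kinetic resolution or chiral SFC.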